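**Strategy.** Ring A, the cyclohex-2-ene-1,4-dione fused along C4a–C9a (fluorene numbering: C9a bears prenyl, C4a the arene), is treated as an oxidised cyclohexene and cut at C1–C9a and C4–C4a. A single enantioselective Diels–Alder reaction of 4,7-dimethoxy-2-prenylinden-1-one with (1E,3E)-1,4-diacetoxybutadiene closes ring A cis-fused, makes C9a quaternary, sets C4a and puts oxygen on both future carbonyl carbons. The feature exploited is the C4a–C9a bond lying next to C9. As a ketone, C9 activates that alkene. Afterwards it accepts the methallyl unit whose aldol closure onto C4a builds ring B.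

Key step: step 3

Numbering: fluorene numbering is used for all tricyclic compounds. Ring A is C1–C4, C4a and C9a; the arene is C4b–C8a; C9 is the benzylic carbon. The bridge of ring B is C10 (CH2 on C9), C11 (C–CH3) and C12 (on C4a).

Assumption: the complex prepared from (R)-BINOL is taken to leave the C2-Re/C3-Re face of the indenone open; if the opposite sense is found, (S)-BINOL is used and nothing else changes.

Step 1
Reactants: 1 4,7-dimethoxyindan-1-one; 2 1-bromo-3-methylbut-2-ene
Product: 3 rac-4,7-dimethoxy-2-(3-methylbut-2-enyl)indan-1-one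
Conditions: LiN(iPr)2 (1.05 equiv), THF, −78 °C; then 2, −78 → 0 °C
Reagents that add atoms: none
Why: Lithium enolate alkylation (SN2 on the primary allylic bromide) at C2, the only enolisable carbon, gives a racemic stereocentre that disappears in step 2.

Step 2
Reactants: 3 rac-4,7-dimethoxy-2-(3-methylbut-2-enyl)indan-1-one
Product: 6 4,7-dimethoxy-2-(3-methylbut-2-enyl)-1H-inden-1-one, via selenide 4 (not isolated), via selenoxide 5 (not isolated)
Conditions: LiN(iPr)2, THF, −78 °C; PhSeBr, −78 °C; then AcOH, 30% H2O2, 0 °C → rt; extracted into CH2Cl2, dried and used at once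
Reagents that add atoms: none
Why: Enolate α-selenenylation followed by selenoxide syn elimination toward the ring C3–H, which is benzylic and held eclipsed with the C–Se bond in the flat five-membered ring, dehydrogenates the ketone without any electrophilic halogen that would attack the prenyl alkene or the electron-rich arene.

Step 3
Reactants: 6 4,7-dimethoxy-2-(3-methylbut-2-enyl)-1H-inden-1-one; 7 (1E,3E)-buta-1,3-diene-1,4-diyl diacetate
Product: 8 (1R,4S,4aR,9aS)-5,8-dimethoxy-9a-(3-methylbut-2-enyl)-9-oxo-4,4a,9,9a-tetrahydro-1H-fluorene-1,4-diyl diacetate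
Conditions: TiCl2(OiPr)2 (20 mol %), (R)-BINOL (22 mol %), 4 Å MS for catalyst formation, 7 (2 equiv), CH2Cl2/toluene, −20 °C → rt
Reagents that add atoms: none
Why: The titanium binaphtholate binds the C1 carbonyl oxygen together with the peri 7-methoxy oxygen of 6, which lowers the LUMO of the strained C2=C3 bond, and the s-cis diene 7 then adds in a concerted, suprafacial–suprafacial normal-demand [4+2] cycloaddition. The closest known reaction type is the Lewis acid-catalysed Diels–Alder reaction of 2-substituted indenones with oxygenated butadienes, in its asymmetric form the titanium–BINOL-catalysed addition of acyloxybutadienes to peri-oxygenated quinones. Ring A is closed in intermolecular [4+2] mode by the two new bonds C1–C9a and C4–C4a, and because both form on one face of a ring alkene the fusion can only be cis. C9a (S) and C4a (R) are controlled together by the ligand, which must leave the C2-Re/C3-Re face open, whereas C1 (R) and C4 (S) follow from the E,E geometry of 7 (acetoxy groups mutually cis) and from the endo orientation of the indenone under the diene (acetoxy groups cis to C9 and to the arene). The step needs only enantiofacial selectivity, secured by the rigid two-point chelation that the 7-methoxy group offers; regioselectivity is no issue because 7 is symmetric, the unactivated prenyl alkene does not compete, and endo/exo leakage does not affect the final stereochemistry since C1 and C4 end as carbonyl carbons.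

Step 4
Reactants: 8 (1R,4S,4aR,9aS)-5,8-dimethoxy-9a-(3-methylbut-2-enyl)-9-oxo-4,4a,9,9a-tetrahydro-1H-fluorene-1,4-diyl diacetate
Product: 9 (1R,4S,4aS,9R,9aR)-9-hydroxy-5,8-dimethoxy-9a-(3-methylbut-2-enyl)-4,4a,9,9a-tetrahydro-1H-fluorene-1,4-diyl diacetate (9-OH cis to the 1-acetoxy group)
Conditions: NaBH4, CeCl3·7H2O, MeOH/THF, −20 → 0 °C; pH 7 buffer quench
Reagents that add atoms: none
Why: In this Luche reduction the cerium salt activates the hindered aryl ketone so that borohydride adds at low temperature in a nearly neutral medium that spares the acetates and suppresses acetyl migration, hydride arriving on the convex face (side of prenyl and H-4a) to give a carbinol centre that is erased by ionisation in step 5.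

Step 5
Reactants: 9 (1R,4S,4aS,9R,9aR)-9-hydroxy diacetate; 10 trimethyl(2-methylallyl)silane
Product: 11 (1R,4S,4aS,9S,9aS)-5,8-dimethoxy-9-(2-methylallyl)-9a-(3-methylbut-2-enyl)-4,4a,9,9a-tetrahydro-1H-fluorene-1,4-diyl diacetate (methallyl cis to prenyl)
Conditions: 10 (3 equiv), Bi(OTf)3 (5 mol %), CH2Cl2, −20 → 0 °C
Reagents that add atoms: none
Why: In this Hosomi–Sakurai-type SN1 allylation of a benzylic alcohol only C9–OH ionises, because its cation is stabilised by the ortho 8-methoxy group and has no β-hydrogen to lose, while the electron-poor endo acetoxy group on C1 disfavours retro-Prins cleavage of C1–C9a and covers the concave face, so 10 bonds through its =CH2 terminus on the convex face syn to prenyl and sets C9 (S) with H-9 toward ring A.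

Step 6
Reactants: 11 (1R,4S,4aS,9S,9aS)-9-(2-methylallyl) diacetate
Product: 14 (1R,4S,4aS,9S,9aS)-9-(3-hydroxy-2-methylpropyl)-5,8-dimethoxy-9a-(3-methylbut-2-enyl)-4,4a,9,9a-tetrahydro-1H-fluorene-1,4-diol (epimers at the side-chain CH), via alkylborane 12 (not isolated), via diacetate alcohol 13 (not isolated)
Conditions: 9-BBN (1.3 equiv), THF, 0 °C → rt; then 3 M NaOH, 30% H2O2, MeOH, 0 → 40 °C
Reagents that add atoms: hydrogen peroxide, OO
Why: In this Brown hydroboration–oxidation 9-BBN adds anti-Markovnikov to the terminal 1,1-disubstituted alkene much faster than to the trisubstituted prenyl or the flanked ring A alkene, and alkaline peroxide replaces boron by OH and saponifies both acetates in the same pot, the new methyl-bearing centre being an epimer mixture that is levelled in step 8 and erased in step 9.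

Step 7
Reactants: 14 (1R,4S,4aS,9S,9aS)-triol
Product: 15 3-[(4aR,9R,9aS)-5,8-dimethoxy-9a-(3-methylbut-2-enyl)-1,4-dioxo-4,4a,9,9a-tetrahydro-1H-fluoren-9-yl]-2-methylpropanal (epimers at C2 of the propanal)
Conditions: Dess–Martin periodinane (3.5 equiv), CH2Cl2, 0 °C → rt
Reagents that add atoms: none
Why: The Dess–Martin oxidation takes both allylic carbinols to the ene-dione and the primary alcohol to the aldehyde in one mild operation that leaves alkenes, arene and the cis ring fusion untouched and creates no stereocentre.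

Step 8
Reactants: 15 ene-dione aldehyde
Product: 16 (4aR,9R,9aS,11S,12R)-12-hydroxy-5,8-dimethoxy-11-methyl-9a-(3-methylbut-2-enyl)-4a,9-propano-bridged 9,9a-dihydro-4aH-fluorene-1,4-dione
Conditions: DBU (0.2 equiv), CH2Cl2, 0 °C → rt, argon
Reagents that add atoms: none
Why: In this intramolecular aldol addition (6-enolexo-exo-trig) DBU reversibly enolises C4a–H, which is α to C4=O and benzylic, and the aldehyde tethered on the prenyl face of C9 can reach planar C4a only from that face, so C4a becomes quaternary with ring A still cis-fused, while reversible aldol addition and aldehyde epimerisation should funnel C11 and C12 to the diequatorial isomer whose OH is hydrogen-bonded to C4=O.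

Step 9
Reactants: 16 aldol
Product: 18 (4aR,9R,9aS)-5,8-dimethoxy-9a-(3-methylbut-2-enyl)-4a,9-(2-methylprop-1-ene-1,3-diyl)-9,9a-dihydro-4aH-fluorene-1,4-dione (C1 of the bridge on C4a), via sulfamate 17 (not isolated)
Conditions: methyl N-(triethylammoniosulfonyl)carbamate (Burgess reagent, 2.5 equiv), toluene, rt → 70 °C
Reagents that add atoms: none
Why: In this Burgess dehydration the equatorial C12 sulfamate and the axial H-11 are syn-clinal and reach syn-periplanarity as ring B flexes, C4a carries no hydrogen so the thermal syn elimination can only give the C11=C12 alkene, and fast O-sulfonylation shuts off retro-aldol cleavage.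

Step 10
Reactants: 18 dimethyl ether of the target
Product: 20 CNP0513322.1 (4aR,9R,9aS)-5,8-dihydroxy-9a-(3-methylbut-2-enyl)-4a,9-(2-methylprop-1-ene-1,3-diyl)-9,9a-dihydro-4aH-fluorene-1,4-dione, via quinone 19 (not isolated)
Conditions: (NH4)2Ce(NO3)6 (2.5 equiv), MeCN/H2O, 0 °C; then EtOAc, aq. Na2S2O4, rt, brief shaking
Reagents that add atoms: water, O
Why: Oxidative demethylation of the hydroquinone dimethyl ether by (NH4)2Ce(NO3)6, with water attacking the ipso carbons, avoids the Lewis or Brønsted acids that would attack the two trisubstituted alkenes, and brief dithionite reduction touches only the benzoquinone, which is a far stronger oxidant than the non-aromatisable ene-dione, so the three stereocentres stay as set.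

**Compound list**
1 | 4,7-dimethoxyindan-1-one | COc1ccc(OC)c2c1CCC2=O | starting material
2 | 1-bromo-3-methylbut-2-ene | CC(C)=CCBr | starting material
3 | rac-4,7-dimethoxy-2-(3-methylbut-2-enyl)indan-1-one | CC(C)=CCC1Cc2c(OC)ccc(OC)c2C1=O | intermediate
4 | rac-4,7-dimethoxy-2-(3-methylbut-2-enyl)-2-(phenylselanyl)indan-1-one | CC(C)=CCC1([Se]c2ccccc2)Cc2c(OC)ccc(OC)c2C1=O | intermediate
5 | selenoxide of 4 | CC(C)=CCC1([Se](=O)c2ccccc2)Cc2c(OC)ccc(OC)c2C1=O | intermediate
6 | 4,7-dimethoxy-2-(3-methylbut-2-enyl)-1H-inden-1-one | CC(C)=CCC1=Cc2c(OC)ccc(OC)c2C1=O | intermediate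
7 | (1E,3E)-buta-1,3-diene-1,4-diyl diacetate | CC(=O)O/C=C/C=C/OC(C)=O | starting material
8 | (1R,4S,4aR,9aS)-5,8-dimethoxy-9a-(3-methylbut-2-enyl)-9-oxo-4,4a,9,9a-tetrahydro-1H-fluorene-1,4-diyl diacetate | CC(C)=CC[C@@]12[C@H](OC(C)=O)C=C[C@H](OC(C)=O)[C@@H]1c1c(OC)ccc(OC)c1C2=O | intermediate
9 | (1R,4S,4aS,9R,9aR)-9-hydroxy analogue of 8 | CC(C)=CC[C@@]12[C@H](OC(C)=O)C=C[C@H](OC(C)=O)[C@@H]1c1c(OC)ccc(OC)c1[C@@H]2O | intermediate
10 | trimethyl(2-methylallyl)silane | C=C(C)C[Si](C)(C)C | starting material
11 | (1R,4S,4aS,9S,9aS)-5,8-dimethoxy-9-(2-methylallyl)-9a-(3-methylbut-2-enyl)-4,4a,9,9a-tetrahydro-1H-fluorene-1,4-diyl diacetate | CC(C)=CC[C@@]12[C@H](OC(C)=O)C=C[C@H](OC(C)=O)[C@@H]1c1c(OC)ccc(OC)c1[C@H]2CC(C)=C | intermediate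
12 | B-alkyl-9-borabicyclo[3.3.1]nonane from 11 (boron on the terminal side-chain CH2) | CC(C)=CC[C@@]12[C@H](OC(C)=O)C=C[C@H](OC(C)=O)[C@@H]1c1c(OC)ccc(OC)c1[C@H]2CC(C)CB1C2CCCC1CCC2 | intermediate
13 | 9-(3-hydroxy-2-methylpropyl) diacetate | CC(C)=CC[C@@]12[C@H](OC(C)=O)C=C[C@H](OC(C)=O)[C@@H]1c1c(OC)ccc(OC)c1[C@H]2CC(C)CO | intermediate
14 | (1R,4S,4aS,9S,9aS)-9-(3-hydroxy-2-methylpropyl)-5,8-dimethoxy-9a-(3-methylbut-2-enyl)-4,4a,9,9a-tetrahydro-1H-fluorene-1,4-diol | CC(C)=CC[C@@]12[C@H](O)C=C[C@H](O)[C@@H]1c1c(OC)ccc(OC)c1[C@H]2CC(C)CO | intermediate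
15 | 3-[(4aR,9R,9aS)-5,8-dimethoxy-9a-(3-methylbut-2-enyl)-1,4-dioxo-4,4a,9,9a-tetrahydro-1H-fluoren-9-yl]-2-methylpropanal | CC(C)=CC[C@@]12C(=O)C=CC(=O)[C@@H]1c1c(OC)ccc(OC)c1[C@H]2CC(C)C=O | intermediate
16 | (4aR,9R,9aS,11S,12R)-12-hydroxy-11-methyl bridged aldol | CC(C)=CC[C@@]12C(=O)C=CC(=O)[C@@]13[C@H](O)[C@@H](C)C[C@@H]2c1c(OC)ccc(OC)c13 | intermediate
17 | triethylammonium C12 N-(methoxycarbonyl)sulfamate of 16 | CC(C)=CC[C@@]12C(=O)C=CC(=O)[C@@]13[C@H](OS(=O)(=O)[N-]C(=O)OC)[C@@H](C)C[C@@H]2c1c(OC)ccc(OC)c13.CC[NH+](CC)CC | intermediate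
18 | (4aR,9R,9aS)-5,8-di-O-methyl ether of the target | CC(C)=CC[C@@]12C(=O)C=CC(=O)[C@@]13C=C(C)C[C@@H]2c1c(OC)ccc(OC)c13 | intermediate
19 | (4aS,9R,9aS)-1,4,5,8-tetraone (benzoquinone form of the target) | CC(C)=CC[C@@]12C(=O)C=CC(=O)[C@@]13C=C(C)C[C@@H]2C2=C3C(=O)C=CC2=O | intermediate
20 | CNP0513322.1, (4aR,9R,9aS) | CC(C)=CC[C@@]12C(=O)C=CC(=O)[C@@]13C=C(C)C[C@@H]2c1c(O)ccc(O)c13 | target

**Count.** Total steps: 10. Longest linear sequence: 10 (1 → 20).

**Steps most likely to fail**

**Step 3.**
- What may go wrong: the doubly acyloxylated diene may add too slowly to the trisubstituted, donor-substituted dienophile at the temperatures the titanium complex tolerates. The complex may also discriminate poorly between the two faces.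
- Fallback (racemic cycloaddition plus classical resolution), setting out from 6 and 7: the cycloaddition is run without chiral ligand under high pressure (about 12 kbar, CH2Cl2) or in hot toluene. This gives 8 together with the mirror-image adduct ent-8 F1.
- Reduction as in step 4 gives 9 and the mirror-image alcohol ent-9 F2.
- Esterification with (S)-2-methoxy-2-phenylacetic acid (DCC, DMAP) gives the (S)-2-methoxy-2-phenylacetate of 9 F3 and the (S)-2-methoxy-2-phenylacetate of ent-9 F4. These are separated by chromatography or crystallisation.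
- F3 is ionised directly under the conditions of step 5, its ester serving as the benzylic leaving group. The route is rejoined at 11.

**Step 5.**
- What may go wrong: the silane may attack on the concave face, giving a C9 epimer that cannot close ring B. The cation may also be lost through skeletal migration.

**Step 2.**
- What may go wrong: the selenoxide may eliminate toward the allylic CH2 of the side chain instead of the ring CH2. The indenone may also dimerise during handling.
- Fallback (aldol/E1cB construction that can place the double bond only in the ring), setting out from 2: alkylation of the lithium enolate of N-methoxy-N-methylacetamide with 2 gives N-methoxy-N,5-dimethylhex-4-enamide F5.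
- 2,5-Dimethoxybenzaldehyde is masked in situ as its lithium α-amino alkoxide with LiN(CH3)CH2CH2N(CH3)2. It is lithiated with n-BuLi at C6, between the masked formyl group and the methoxy group, and acylated with F5. Acidic work-up gives 3,6-dimethoxy-2-(5-methylhex-4-enoyl)benzaldehyde F6.
- Catalytic K2CO3 in MeOH closes F6 by 5-exo aldol addition to 3-hydroxy-4,7-dimethoxy-2-(3-methylbut-2-enyl)indan-1-one F7.
- MsCl/Et3N (CH2Cl2, 0 °C) forms the C3 mesylate F8, which loses mesylate by E1cB through the acidic C2–H. The route is rejoined at 6.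

**Further compounds**
F1 | step 3 | mirror-image adduct ent-8 | CC(C)=CC[C@]12[C@@H](OC(C)=O)C=C[C@@H](OC(C)=O)[C@H]1c1c(OC)ccc(OC)c1C2=O
F2 | step 3 | mirror-image alcohol ent-9 | CC(C)=CC[C@]12[C@@H](OC(C)=O)C=C[C@@H](OC(C)=O)[C@H]1c1c(OC)ccc(OC)c1[C@H]2O
F3 | step 3 | (S)-2-methoxy-2-phenylacetate of 9 | CC(C)=CC[C@@]12[C@H](OC(C)=O)C=C[C@H](OC(C)=O)[C@@H]1c1c(OC)ccc(OC)c1[C@@H]2OC(=O)[C@@H](OC)c1ccccc1
F4 | step 3 | (S)-2-methoxy-2-phenylacetate of ent-9 | CC(C)=CC[C@]12[C@@H](OC(C)=O)C=C[C@@H](OC(C)=O)[C@H]1c1c(OC)ccc(OC)c1[C@H]2OC(=O)[C@@H](OC)c1ccccc1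
F5 | step 2 | N-methoxy-N,5-dimethylhex-4-enamide | CON(C)C(=O)CCC=C(C)C
F6 | step 2 | 3,6-dimethoxy-2-(5-methylhex-4-enoyl)benzaldehyde | COc1ccc(OC)c(C(=O)CCC=C(C)C)c1C=O
F7 | step 2 | 3-hydroxy-4,7-dimethoxy-2-(3-methylbut-2-enyl)indan-1-one | CC(C)=CCC1C(O)c2c(OC)ccc(OC)c2C1=O
F8 | step 2 | C3 mesylate | CC(C)=CCC1C(OS(C)(=O)=O)c2c(OC)ccc(OC)c2C1=O
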